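**Retrosynthetic overview**
- The target is reached from its penta-O-benzyl ether by one global debenzylation that spares both alkenes.
- Key disconnection: the aryl–O–vinyl bond (O-3 of the central ring A to the α-carbon of the ring B acrylate). It is cut to a ring A phenol (tri-O-benzyl methyl rosmarinate) and methyl (Z)-α-bromo-3,4-bis(benzyloxy)cinnamate, joined by light-driven nickel-catalysed C(sp2)–O coupling.
- The tri-O-benzyl methyl rosmarinate comes from 4-(benzyloxy)-3-hydroxybenzaldehyde and the malonic half-ester of benzylated methyl (R)-danshensu (Knoevenagel–Doebner). The only stereocenter is bought in sodium danshensu.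
- The bromocinnamate comes from 3,4-bis(benzyloxy)benzaldehyde by bromo-Wittig olefination.
- No ring is formed: rings A (central), B (enol-ether side) and C (lactate side) are all bought as benzene derivatives.

Assumption: the SMILES is read as the (R)-lactate, the E caffeoyl alkene and the Z enol ether (aryl trans to the ester); sodium danshensu is taken as a catalogue chiral-pool material.

**Route**

Step 1
Reactants: 1 sodium (2R)-3-(3,4-dihydroxyphenyl)-2-hydroxypropanoate (sodium danshensu)
Product: 2 methyl (2R)-3-(3,4-dihydroxyphenyl)-2-hydroxypropanoate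
Conditions: HCl (1.25 M in MeOH, 3 equiv), 40 °C, 12 h, N2
Reagents that add atoms: methanol CO
Why: Fischer esterification under anhydrous acid; the (R) stereocenter bought with 1 is not touched.

Step 2
Reactants: 2 methyl (2R)-3-(3,4-dihydroxyphenyl)-2-hydroxypropanoate
Product: 3 methyl (2R)-3-[3,4-bis(benzyloxy)phenyl]-2-hydroxypropanoate
Conditions: BnBr (2.1 equiv), K2CO3 (2.5 equiv), acetone, reflux, 12 h, N2
Reagents that add atoms: benzyl bromide BrCc1ccccc1
Why: Williamson etherification in which K2CO3 deprotonates only the two phenols, so the secondary alcohol, the methyl ester and the stereocenter stay as they are.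

Step 3
Reactants: 3 methyl (2R)-3-[3,4-bis(benzyloxy)phenyl]-2-hydroxypropanoate; 4 4-(benzyloxy)-3-hydroxybenzaldehyde
Product: 6 methyl (2R)-3-[3,4-bis(benzyloxy)phenyl]-2-{[(2E)-3-[4-(benzyloxy)-3-hydroxyphenyl]prop-2-enoyl]oxy}propanoate, via malonic half-ester 5 (not isolated)
Conditions: Meldrum's acid (1.2 equiv), toluene, 100 °C, 5 h; then 4 (1.3 equiv), pyridine, piperidine (0.2 equiv), 70 °C, 12 h
Reagents that add atoms: Meldrum's acid CC1(C)OC(=O)CC(=O)O1
Why: Acyl transfer from Meldrum's acid to the alcohol gives the malonic half-ester, which undergoes decarboxylative Knoevenagel–Doebner condensation with 4 to the thermodynamically favoured E cinnamate; the stereocenter is only acylated on oxygen, so (R) is retained.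

Step 4
Reactants: 7 3,4-bis(benzyloxy)benzaldehyde
Product: 9 methyl (2Z)-3-[3,4-bis(benzyloxy)phenyl]-2-bromoprop-2-enoate, via bromo ylide 8 (not isolated)
Conditions: Ph3P=CHCO2Me (1.3 equiv), NBS (1.35 equiv), CH2Cl2, –20 °C, 30 min; then 7, rt to 40 °C, 16 h
Reagents that add atoms: methyl (triphenylphosphoranylidene)acetate COC(=O)C=P(c1ccccc1)(c1ccccc1)c1ccccc1; N-bromosuccinimide O=C1CCC(=O)N1Br
Why: Wittig olefination with the stabilised bromo ylide made in the flask places the ester trans to the aryl group, which is the (Z)-bromoalkene.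

Step 5
Reactants: 6 methyl (2R)-3-[3,4-bis(benzyloxy)phenyl]-2-{[(2E)-3-[4-(benzyloxy)-3-hydroxyphenyl]prop-2-enoyl]oxy}propanoate; 9 methyl (2Z)-3-[3,4-bis(benzyloxy)phenyl]-2-bromoprop-2-enoate (1.3 equiv)
Product: 10 methyl (2R)-3-[3,4-bis(benzyloxy)phenyl]-2-{[(2E)-3-[4-(benzyloxy)-3-{[(1Z)-1-[3,4-bis(benzyloxy)phenyl]-3-methoxy-3-oxoprop-1-en-2-yl]oxy}phenyl]prop-2-enoyl]oxy}propanoate
Conditions: NiBr2·glyme (10 mol%), 4,4'-di-tert-butyl-2,2'-bipyridine (dtbbpy, 12 mol%), quinuclidine (1.5 equiv), DMA, 427 nm LEDs, 25 °C, Ar, 18 h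
Reagents that add atoms: none
Why: Proposed new method: photocatalyst-free, light-driven nickel-catalysed O-vinylation of a phenol with an α-bromoacrylate – 427 nm light (not absorbed by either cinnamate, so no E/Z photoisomerisation) reduces the (dtbbpy)NiBr2–amine complex by ligand-to-metal charge transfer to monovalent nickel, whose phenoxide (from 6 and quinuclidine) adds oxidatively to the activated C(sp2)–Br bond of 9 to give a trivalent nickel vinyl aryloxide that reductively eliminates the vinyl C–O bond with retention of the Z geometry (also the thermodynamically preferred one), while off-cycle divalent nickel vinyl bromide is returned to the cycle by light-induced Ni–C homolysis; the mild amine base at 25 °C avoids dehydrobromination of 9 to the propiolate, which would lead to the β-aryloxy isomer, and no new stereocenter is formed; closest known reaction type: light-driven nickel-catalysed C–O cross-coupling of aryl bromides with alcohols and phenols (and copper-catalysed Ullmann O-vinylation), not shown for α-bromoacrylates with phenols.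

Step 6
Reactants: 10 methyl (2R)-3-[3,4-bis(benzyloxy)phenyl]-2-{[(2E)-3-[4-(benzyloxy)-3-{[(1Z)-1-[3,4-bis(benzyloxy)phenyl]-3-methoxy-3-oxoprop-1-en-2-yl]oxy}phenyl]prop-2-enoyl]oxy}propanoate
Product: 11 methyl (2R)-3-(3,4-dihydroxyphenyl)-2-{[(2E)-3-[3-{[(1Z)-1-(3,4-dihydroxyphenyl)-3-methoxy-3-oxoprop-1-en-2-yl]oxy}-4-hydroxyphenyl]prop-2-enoyl]oxy}propanoate (CNP0178751.1)
Conditions: BCl3 (1 M in CH2Cl2, 12 equiv), pentamethylbenzene (15 equiv), CH2Cl2, –78 °C, 1 h; then MeOH/H2O quench
Reagents that add atoms: none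
Why: Lewis-acid debenzylation with pentamethylbenzene as a non-basic benzyl-cation scavenger cleaves the five aryl benzyl ethers at –78 °C and leaves both alkenes, the three esters, the vinyl ether and the stereocenter alone, which hydrogenolysis would not.

**Compound list**

1 | sodium (2R)-3-(3,4-dihydroxyphenyl)-2-hydroxypropanoate | O[C@H](Cc1ccc(O)c(O)c1)C(=O)[O-].[Na+] | starting material
2 | methyl (2R)-3-(3,4-dihydroxyphenyl)-2-hydroxypropanoate | O[C@H](Cc1ccc(O)c(O)c1)C(=O)OC | intermediate
3 | methyl (2R)-3-[3,4-bis(benzyloxy)phenyl]-2-hydroxypropanoate | O[C@H](Cc1ccc(OCc2ccccc2)c(OCc2ccccc2)c1)C(=O)OC | intermediate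
4 | 4-(benzyloxy)-3-hydroxybenzaldehyde | O=Cc1ccc(OCc2ccccc2)c(O)c1 | starting material
5 | 3-{[(2R)-3-[3,4-bis(benzyloxy)phenyl]-1-methoxy-1-oxopropan-2-yl]oxy}-3-oxopropanoic acid (malonic half-ester) | OC(=O)CC(=O)O[C@H](Cc1ccc(OCc2ccccc2)c(OCc2ccccc2)c1)C(=O)OC | intermediate
6 | methyl (2R)-3-[3,4-bis(benzyloxy)phenyl]-2-{[(2E)-3-[4-(benzyloxy)-3-hydroxyphenyl]prop-2-enoyl]oxy}propanoate | O=C(/C=C/c1ccc(OCc2ccccc2)c(O)c1)O[C@H](Cc1ccc(OCc2ccccc2)c(OCc2ccccc2)c1)C(=O)OC | intermediate
7 | 3,4-bis(benzyloxy)benzaldehyde | O=Cc1ccc(OCc2ccccc2)c(OCc2ccccc2)c1 | starting material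
8 | methyl bromo(triphenylphosphoranylidene)acetate (bromo ylide) | COC(=O)C(Br)=P(c1ccccc1)(c1ccccc1)c1ccccc1 | intermediate
9 | methyl (2Z)-3-[3,4-bis(benzyloxy)phenyl]-2-bromoprop-2-enoate | COC(=O)/C(Br)=C/c1ccc(OCc2ccccc2)c(OCc2ccccc2)c1 | intermediate
10 | methyl (2R)-3-[3,4-bis(benzyloxy)phenyl]-2-{[(2E)-3-[4-(benzyloxy)-3-{[(1Z)-1-[3,4-bis(benzyloxy)phenyl]-3-methoxy-3-oxoprop-1-en-2-yl]oxy}phenyl]prop-2-enoyl]oxy}propanoate | COC(=O)/C(=C/c1ccc(OCc2ccccc2)c(OCc2ccccc2)c1)Oc1cc(/C=C/C(=O)O[C@H](Cc2ccc(OCc3ccccc3)c(OCc3ccccc3)c2)C(=O)OC)ccc1OCc1ccccc1 | intermediate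
11 | methyl (2R)-3-(3,4-dihydroxyphenyl)-2-{[(2E)-3-[3-{[(1Z)-1-(3,4-dihydroxyphenyl)-3-methoxy-3-oxoprop-1-en-2-yl]oxy}-4-hydroxyphenyl]prop-2-enoyl]oxy}propanoate | COC(=O)/C(=C/c1ccc(O)c(O)c1)Oc1cc(/C=C/C(=O)O[C@H](Cc2ccc(O)c(O)c2)C(=O)OC)ccc1O | target

**Step count and risks**

Total step count: 6 (steps 3 and 4 are one-pot operations with a non-isolated intermediate each).
Longest linear sequence: 5 steps (1 → 2 → 3 → 6 → 10 → 11, that is steps 1, 2, 3, 5 and 6).

The three steps most likely to fail:

Step 5 (the proposed new coupling). The risks are no turnover with a vinyl bromide, hydrodebromination of 9, and partial loss of the Z geometry. The fallback uses known chemistry, sets out from 6 and comes back at 10. Rh2(OAc)4 (2 mol%) catalysed O–H insertion of the phenol of 6 into the carbenoid from trimethyl diazophosphonoacetate (toluene, 80 °C) gives the α-aryloxy phosphonoacetate F1, a diastereomer mixture at the new phosphorus-bearing carbon, which is destroyed in the next operation. Horner–Wadsworth–Emmons olefination of F1 with aldehyde 7 (LiCl, DBU, MeCN, 0 °C to rt) then gives 10, with the Z isomer predominating and separable.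

Step 3 (acylation and Knoevenagel–Doebner in one pot). The risks are slow acylation of the hindered α-hydroxy ester, decarboxylation of the half-ester before condensation, and some epimerisation in warm pyridine/piperidine. The fallback sets out from 3 and comes back at 6. Steglich acylation of 3 with diethylphosphonoacetic acid (DCC, DMAP cat., CH2Cl2, 0 °C) gives the phosphonoacetate ester F2. Masamune–Roush Horner–Wadsworth–Emmons olefination of F2 with aldehyde 4 (LiCl, DBU 2.2 equiv, MeCN, rt) then gives 6 as the E alkene under milder, non-decarboxylative conditions.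

Step 6 (five-fold debenzylation). The risks are incomplete cleavage or boron chelation that attacks the ester or vinyl ether oxygens. The fallback sets out from 10 and comes back at 11. It is a Brønsted-acid push–pull debenzylation (TFA, thioanisole 25 equiv, rt, 3–6 h), in which the protonated ethers hand the benzyl group to sulfur in an SN2-type step and no Lewis acid is present. This changes the reagent class and mechanism, not the bond cleaved or the stage. No new compound arises (F0).

**Further compounds**

F1 | step 5 | α-aryloxy phosphonoacetate, methyl (2R)-3-[3,4-bis(benzyloxy)phenyl]-2-{[(2E)-3-[4-(benzyloxy)-3-{[1-(dimethoxyphosphoryl)-2-methoxy-2-oxoethyl]oxy}phenyl]prop-2-enoyl]oxy}propanoate | COC(=O)C(Oc1cc(/C=C/C(=O)O[C@H](Cc2ccc(OCc3ccccc3)c(OCc3ccccc3)c2)C(=O)OC)ccc1OCc1ccccc1)P(=O)(OC)OC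
F2 | step 3 | phosphonoacetate ester, methyl (2R)-3-[3,4-bis(benzyloxy)phenyl]-2-{[2-(diethoxyphosphoryl)acetyl]oxy}propanoate | CCOP(=O)(OCC)CC(=O)O[C@H](Cc1ccc(OCc2ccccc2)c(OCc2ccccc2)c1)C(=O)OC
F0 | step 6 | none | none
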